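**Retrosynthetic overview**
1. The 2α-alcohol comes from Luche reduction of a 2-ketone. The seven-membered ring is closed by intramolecular Friedel–Crafts acylation (C12–C13) of a C1-(2-furyl) keto acid, and the furan is joined to C1 by a Mukaiyama aldol-type addition of the ring A silyl dienol ether to 2,5-dimethoxy-2,5-dihydrofuran.
2. The 2-oxo-Δ3-18,19-olide comes from allylic oxidation of the lactone made by Pd-catalysed carbonylative lactonization of a C4 enol triflate onto the C19 hydroxymethyl.
3. Ring B substituents: β-face hydroboration of a Δ7-8-methyl alkene gives 7β-O/8α-Me; Li/NH3 reductive alkylation of the octalone sets C9 and C10.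
4. The decalin comes from a Robinson annulation. Its key C5–C6 bond is made by intermolecular Michael addition of 2-allylcyclohexane-1,3-dione to ethyl vinyl ketone, and a D-phenylalanine-mediated aldol condensation then sets C5. The angular allyl becomes C19.
5. Ring order: A (from the dione) → B (annulation) → lactone → furan → seven-membered ring.

Convention and assumption: locants follow clerodane numbering of the target (decalin C1–C10, ring A = C1–C5/C10, ring B = C5–C10; C11, C12 on C9; furan C13–C16 with C16 on C1; C17 on C8; C18 = lactone C=O on C4; C19 = OCH2 on C5; C20 on C9). α is the face of C19 and C20, β the face of H-10. The target is taken as (1S,2S,5S,7S,8S,9R,10R), as encoded in the given SMILES.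

**Step 1**
Reactants: 1 cyclohexane-1,3-dione; 2 allyl bromide
Product: 3 2-allylcyclohexane-1,3-dione
Conditions: KOH, H2O, Cu powder (cat.), 0 °C → rt
Reagents that add atoms: none
Why: SN2 C-allylation of the 1,3-dione enolate in water, with copper suppressing O-allylation; no stereocenter is formed.

**Step 2**
Reactants: 3 2-allylcyclohexane-1,3-dione; 4 ethyl vinyl ketone (pent-1-en-3-one)
Product: 5 2-allyl-2-(3-oxopentyl)cyclohexane-1,3-dione
Conditions: Et3N (0.1 equiv), hydroquinone (trace), EtOAc, 60 °C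
Reagents that add atoms: none
Why: Amine-catalysed intermolecular Michael addition of the acidic 2-substituted 1,3-dione to the enone joins the two fragments at the future C5–C6 bond and creates the still prochiral quaternary carbon.

**Step 3**
Reactants: 5 2-allyl-2-(3-oxopentyl)cyclohexane-1,3-dione
Product: 6 (8aS)-8a-allyl-5-methyl-3,4,8,8a-tetrahydronaphthalene-1,6(2H,7H)-dione
Conditions: D-phenylalanine (1.0 equiv), (1R)-(−)-10-camphorsulfonic acid (0.5 equiv), DMF, 30 → 70 °C
Reagents that add atoms: none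
Why: The Hajos–Parrish–Eder–Sauer–Wiechert enamine aldol condensation (second half of the Robinson annulation) selects one of the two enantiotopic ring ketones, and the D-amino acid gives the (8aS) enone, the enantiomeric series to the L-proline-derived ketone, which fixes C5.

**Step 4**
Reactants: 6 (8aS)-8a-allyl-5-methyl-3,4,8,8a-tetrahydronaphthalene-1,6(2H,7H)-dione
Product: 7 C4 ethylene ketal of 6 (5α-allyl-4,4-ethylenedioxy-Δ9(10)-8-one)
Conditions: ethylene glycol, TsOH·H2O (cat.), 4 Å MS, CH2Cl2, rt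
Reagents that add atoms: ethylene glycol, OCCO
Why: Acid-catalysed ketalization is chemoselective for the saturated C4 ketone because the C8 carbonyl is deactivated by conjugation; C5 is untouched.

**Step 5**
Reactants: 7 C4 ethylene ketal of 6
Product: 8 5α-[(E)-prop-1-enyl] isomer of 7
Conditions: RuHCl(CO)(PPh3)3 (5 mol%), toluene, 110 °C
Reagents that add atoms: none
Why: Ruthenium hydride alkene isomerization (hydrometalation/β-hydride elimination) moves the terminal double bond one position to the more substituted (E)-propenyl group and cannot go further past the quaternary carbon.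

**Step 6**
Reactants: 8 5α-[(E)-prop-1-enyl] isomer of 7
Product: 10 5α-formyl enone ketal (C19 aldehyde), via ozonide 9 (not isolated)
Conditions: O3, CH2Cl2, −78 °C (Sudan Red 7B end point); then Me2S, −78 °C → rt
Reagents that add atoms: ozone, [O-][O+]=O
Why: Criegee ozonolysis with reductive work-up cleaves the electron-rich disubstituted propenyl alkene far faster than the tetrasubstituted, electron-poor enone alkene, leaving C19 as an aldehyde.

**Step 7**
Reactants: 10 5α-formyl enone ketal
Product: 11 5α-hydroxymethyl enone ketal (C19 alcohol)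
Conditions: NaBH4 (0.5 equiv), MeOH/CH2Cl2, −78 °C
Reagents that add atoms: none
Why: Chemoselective borohydride reduction: the aldehyde reacts at −78 °C while the hindered conjugated ketone does not.

**Step 8**
Reactants: 11 5α-hydroxymethyl enone ketal
Product: 12 C19 triisopropylsilyl ether of 11
Conditions: TIPSOTf, 2,6-lutidine, CH2Cl2, 0 °C
Reagents that add atoms: triisopropylsilyl triflate, CC(C)[Si](C(C)C)(C(C)C)OS(=O)(=O)C(F)(F)F
Why: Silylation of the primary neopentyl alcohol with the reactive silyl triflate; the TIPS ether survives Li/NH3, strong base, borane and mild acid.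

**Step 9**
Reactants: 12 C19 triisopropylsilyl ether of 11; 13 tert-butyl bromoacetate
Product: 15 tert-butyl 9β-acetate keto ester (8-oxo; 9α-Me; 10β-H; 4-ketal; 19-OTIPS), via lithium enolate 14 (not isolated)
Conditions: Li (2.1 equiv), t-BuOH (1.0 equiv), NH3(l)/THF, −78 °C; NH3 evaporated; then 13, THF, −78 → 0 °C
Reagents that add atoms: none
Why: Birch-type reductive alkylation (Stork): protonation at C10 gives the trans-decalin (H-10 β, anti to C19), and the regiodefined enolate is alkylated at C9 from the β face, opposite the axial C19 group, so C20 ends α and C11 β.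

**Step 10**
Reactants: 15 tert-butyl 9β-acetate keto ester
Product: 16 Δ7-8-enol triflate
Conditions: KN(SiMe3)2, PhNTf2, THF, −78 → 0 °C
Reagents that add atoms: N-phenylbis(trifluoromethanesulfonimide), O=S(=O)(N(c1ccccc1)S(=O)(=O)C(F)(F)F)C(F)(F)F
Why: Kinetic deprotonation can only occur at C7 (C9 is quaternary) and the ketone enolate is trapped as the enol triflate.

**Step 11**
Reactants: 16 Δ7-8-enol triflate
Product: 17 Δ7-8-methyl alkene
Conditions: Me2Zn, Pd(PPh3)4 (5 mol%), THF, 0 → 50 °C
Reagents that add atoms: dimethylzinc, C[Zn]C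
Why: Negishi cross-coupling of the enol triflate (oxidative addition to zerovalent palladium, transmetalation from zinc, reductive elimination) installs C17.

**Step 12**
Reactants: 17 Δ7-8-methyl alkene
Product: 19 7β-hydroxy-8α-methyl ester, via alkylborane 18 (not isolated)
Conditions: BH3·THF, THF, 0 °C → rt; then NaOH, H2O2, H2O, 0 °C → rt
Reagents that add atoms: hydrogen peroxide, OO
Why: Brown hydroboration–oxidation: borane adds syn and anti-Markovnikov (B at C7, H at C8) from the β face because the α face is blocked by the axial C19 and C20 groups, and oxidation with retention gives 7β-OH and 8α-CH3.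

**Step 13**
Reactants: 19 7β-hydroxy-8α-methyl ester
Product: 20 7β-acetate
Conditions: Ac2O, pyridine, DMAP (cat.), CH2Cl2, rt
Reagents that add atoms: acetic anhydride, CC(=O)OC(C)=O
Why: Nucleophile-catalysed acylation of the equatorial secondary alcohol; no stereocenter changes.

**Step 14**
Reactants: 20 7β-acetate
Product: 21 4-ketone
Conditions: TsOH·H2O (cat.), acetone/H2O (10:1), 45 °C
Reagents that add atoms: water, O
Why: Acid-catalysed ketal hydrolysis under conditions mild enough for the TIPS ether, the acetate and the tert-butyl ester.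

**Step 15**
Reactants: 21 4-ketone
Product: 22 Δ3-4-enol triflate
Conditions: KN(SiMe3)2, PhNTf2, THF, −78 °C
Reagents that add atoms: N-phenylbis(trifluoromethanesulfonimide), O=S(=O)(N(c1ccccc1)S(=O)(=O)C(F)(F)F)C(F)(F)F
Why: Enolization is possible only toward C3 (C5 is quaternary), and at −78 °C the ketone is deprotonated and trapped as the enol triflate faster than the ester groups react.

**Step 16**
Reactants: 22 Δ3-4-enol triflate
Product: 23 19-hydroxy enol triflate
Conditions: HF·pyridine, THF/pyridine, 0 °C → rt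
Reagents that add atoms: none
Why: Fluoride cleavage of the Si–O bond, driven by the Si–F bond strength; buffered HF leaves the enol triflate and both esters alone.

**Step 17**
Reactants: 23 19-hydroxy enol triflate
Product: 24 Δ3-18,19-olide tert-butyl ester
Conditions: Pd(PPh3)4 (10 mol%), CO (1 atm), Et3N, LiCl, MeCN, 65 °C
Reagents that add atoms: carbon monoxide, [C-]#[O+]
Why: Carbonylative lactonization: oxidative addition of the enol triflate to zerovalent palladium, CO insertion and capture of the acyl palladium by the neighbouring C19 hydroxyl form the five-membered lactone.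

**Step 18**
Reactants: 24 Δ3-18,19-olide tert-butyl ester
Product: 25 2-oxo-Δ3-18,19-olide tert-butyl ester
Conditions: Rh2(cap)4 (dirhodium tetrakis(caprolactamate), Rh2(C6H10NO)4, 1 mol%), t-BuOOH (70% aq., 5 equiv), K2CO3 (0.5 equiv), CH2Cl2, rt
Reagents that add atoms: tert-butyl hydroperoxide, CC(C)(C)OO
Why: Dirhodium caprolactamate/tert-butyl hydroperoxide allylic oxidation: the tert-butylperoxyl radical abstracts hydrogen from C2, the only allylic CH2 (C5 is quaternary), and the resulting peroxide collapses to the ketone.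

**Step 19**
Reactants: 25 2-oxo-Δ3-18,19-olide tert-butyl ester
Product: 26 2-oxo-Δ3-18,19-olide C12 acid
Conditions: CF3CO2H/CH2Cl2 (1:4), 0 °C → rt
Reagents that add atoms: none
Why: Acidolysis of the tert-butyl ester (E1 loss of isobutene) leaves the acetate, lactone and enedione intact.

**Step 20**
Reactants: 26 2-oxo-Δ3-18,19-olide C12 acid; 27 2,5-dimethoxy-2,5-dihydrofuran
Product: 29 1β-(furan-2-yl)-2-oxo acid, via bis-silyl dienol ether 28 (not isolated)
Conditions: TBSOTf (2.5 equiv), Et3N, CH2Cl2, 0 °C; pentane/Celite filtration; then 27, TMSOTf (0.2 equiv), CH2Cl2, −78 → −20 °C; aq. NaHCO3, then silica gel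
Reagents that add atoms: none
Why: Mukaiyama aldol-type addition of the only possible silyl dienol ether (C1=C2) to the oxocarbenium ion of the cyclic acetal, then loss of methanol aromatizes to the furan (a 2-furyl cation equivalent); attack comes from the β face away from axial C19/C20, and C1, being epimerizable, settles as the equatorial 1β epimer.

**Step 21**
Reactants: 29 1β-(furan-2-yl)-2-oxo acid
Product: 31 2,12-dioxo tetracycle (2-dehydro target), via acid chloride 30 (not isolated)
Conditions: 1-chloro-N,N,2-trimethylprop-1-en-1-amine, CH2Cl2, 0 °C; then SnCl4, CH2Cl2 (0.005 M), −78 → −20 °C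
Reagents that add atoms: none
Why: Intramolecular Friedel–Crafts acylation of the 2-alkylfuran at its 3-position, the only ring position the C9 tether can reach, closes the seven-membered ring; only the 1β epimer can cyclize, so C1 is fixed.

**Step 22**
Reactants: 31 2,12-dioxo tetracycle
Product: 32 CNP0182929.2 (7β-acetoxy-2α-hydroxy-12-oxo-1β,16-cyclo furanoclerod-3-en-18,19-olide)
Conditions: NaBH4, CeCl3·7H2O, MeOH/CH2Cl2, −78 °C
Reagents that add atoms: none
Why: Luche reduction: the cerium-activated, strongly electrophilic C2 enone carbonyl is reduced 1,2 in preference to the vinylogous-ester-like furyl ketone, with hydride entering axially from the β face to give the equatorial 2α alcohol trans to the C1–C16 bond.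

**Compound list**
1 | cyclohexane-1,3-dione | O=C1CCCC(=O)C1 | starting material
2 | allyl bromide | C=CCBr | starting material
3 | 2-allylcyclohexane-1,3-dione | C=CCC1C(=O)CCCC1=O | intermediate
4 | ethyl vinyl ketone (pent-1-en-3-one) | CCC(=O)C=C | starting material
5 | 2-allyl-2-(3-oxopentyl)cyclohexane-1,3-dione | CCC(=O)CCC1(CC=C)C(=O)CCCC1=O | intermediate
6 | (8aS)-8a-allyl-5-methyl-3,4,8,8a-tetrahydronaphthalene-1,6(2H,7H)-dione | C=CC[C@@]12CCC(=O)C(C)=C1CCCC2=O | intermediate
7 | C4 ethylene ketal of 6 (5α-allyl-4,4-ethylenedioxy-Δ9(10)-8-one) | C=CC[C@@]12CCC(=O)C(C)=C1CCCC23OCCO3 | intermediate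
8 | 5α-[(E)-prop-1-enyl] isomer of 7 | C/C=C/[C@@]12CCC(=O)C(C)=C1CCCC23OCCO3 | intermediate
9 | ozonide (1,2,4-trioxolane) of 8, mixture at the trioxolane carbons | CC4OOC(O4)[C@@]12CCC(=O)C(C)=C1CCCC23OCCO3 | intermediate
10 | 5α-formyl enone ketal (C19 aldehyde) | O=C[C@@]12CCC(=O)C(C)=C1CCCC23OCCO3 | intermediate
11 | 5α-hydroxymethyl enone ketal (C19 alcohol) | OC[C@@]12CCC(=O)C(C)=C1CCCC23OCCO3 | intermediate
12 | C19 triisopropylsilyl ether of 11 | CC(C)[Si](C(C)C)(C(C)C)OC[C@@]12CCC(=O)C(C)=C1CCCC23OCCO3 | intermediate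
13 | tert-butyl bromoacetate | BrCC(=O)OC(C)(C)C | starting material
14 | lithium Δ8(9)-enolate, trans-fused (10β-H; 4-ketal; 19-OTIPS) | [Li+].[O-]C1=C(C)[C@H]2CCCC3(OCCO3)[C@]2(CO[Si](C(C)C)(C(C)C)C(C)C)CC1 | intermediate
15 | tert-butyl 9β-acetate keto ester (8-oxo; 9α-Me; 10β-H; 4-ketal; 19-OTIPS) | O=C1CC[C@@]2(CO[Si](C(C)C)(C(C)C)C(C)C)C3(OCCO3)CCC[C@@H]2[C@@]1(C)CC(=O)OC(C)(C)C | intermediate
16 | Δ7-8-enol triflate of 15 | FC(F)(F)S(=O)(=O)OC1=CC[C@@]2(CO[Si](C(C)C)(C(C)C)C(C)C)C3(OCCO3)CCC[C@@H]2[C@@]1(C)CC(=O)OC(C)(C)C | intermediate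
17 | Δ7-8-methyl alkene | CC1=CC[C@@]2(CO[Si](C(C)C)(C(C)C)C(C)C)C3(OCCO3)CCC[C@@H]2[C@@]1(C)CC(=O)OC(C)(C)C | intermediate
18 | 7β-boryl-8α-methyl alkylborane (8β-H) | B[C@H]1C[C@@]2(CO[Si](C(C)C)(C(C)C)C(C)C)C3(OCCO3)CCC[C@@H]2[C@](CC(=O)OC(C)(C)C)(C)[C@@H]1C | intermediate
19 | 7β-hydroxy-8α-methyl ester (4-ketal; 19-OTIPS) | O[C@H]1C[C@@]2(CO[Si](C(C)C)(C(C)C)C(C)C)C3(OCCO3)CCC[C@@H]2[C@](CC(=O)OC(C)(C)C)(C)[C@@H]1C | intermediate
20 | 7β-acetate of 19 | CC(=O)O[C@H]1C[C@@]2(CO[Si](C(C)C)(C(C)C)C(C)C)C3(OCCO3)CCC[C@@H]2[C@](CC(=O)OC(C)(C)C)(C)[C@@H]1C | intermediate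
21 | 4-ketone (7β-OAc; 8α-Me; 19-OTIPS) | CC(=O)O[C@H]1C[C@@]2(CO[Si](C(C)C)(C(C)C)C(C)C)C(=O)CCC[C@@H]2[C@](CC(=O)OC(C)(C)C)(C)[C@@H]1C | intermediate
22 | Δ3-4-enol triflate | CC(=O)O[C@H]1C[C@@]2(CO[Si](C(C)C)(C(C)C)C(C)C)C(OS(=O)(=O)C(F)(F)F)=CCC[C@@H]2[C@](CC(=O)OC(C)(C)C)(C)[C@@H]1C | intermediate
23 | 19-hydroxy enol triflate | CC(=O)O[C@H]1C[C@@]2(CO)C(OS(=O)(=O)C(F)(F)F)=CCC[C@@H]2[C@](CC(=O)OC(C)(C)C)(C)[C@@H]1C | intermediate
24 | Δ3-18,19-olide tert-butyl ester | CC(=O)O[C@H]1C[C@@]23COC(=O)C2=CCC[C@@H]3[C@](CC(=O)OC(C)(C)C)(C)[C@@H]1C | intermediate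
25 | 2-oxo-Δ3-18,19-olide tert-butyl ester | CC(=O)O[C@H]1C[C@@]23COC(=O)C2=CC(=O)C[C@@H]3[C@](CC(=O)OC(C)(C)C)(C)[C@@H]1C | intermediate
26 | 2-oxo-Δ3-18,19-olide C12 acid | CC(=O)O[C@H]1C[C@@]23COC(=O)C2=CC(=O)C[C@@H]3[C@](CC(=O)O)(C)[C@@H]1C | intermediate
27 | 2,5-dimethoxy-2,5-dihydrofuran (cis/trans mixture) | COC1C=CC(OC)O1 | starting material
28 | 2-(tert-butyldimethylsilyloxy)-Δ1,3-diene tert-butyldimethylsilyl ester | CC(=O)O[C@H]1C[C@@]23COC(=O)C2=CC(O[Si](C)(C)C(C)(C)C)=C[C@@H]3[C@](CC(=O)O[Si](C)(C)C(C)(C)C)(C)[C@@H]1C | intermediate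
29 | 1β-(furan-2-yl)-2-oxo-Δ3-18,19-olide C12 acid | CC(=O)O[C@H]1C[C@@]23COC(=O)C2=CC(=O)[C@@H](c2ccco2)[C@@H]3[C@](CC(=O)O)(C)[C@@H]1C | intermediate
30 | acid chloride of 29 | CC(=O)O[C@H]1C[C@@]23COC(=O)C2=CC(=O)[C@@H](c2ccco2)[C@@H]3[C@](CC(=O)Cl)(C)[C@@H]1C | intermediate
31 | 2,12-dioxo tetracycle (2-dehydro target) | CC(=O)O[C@H]1C[C@@]23COC(=O)C2=CC(=O)[C@H]2c4occc4C(=O)C[C@@](C)([C@@H]1C)[C@@H]23 | intermediate
32 | CNP0182929.2, (1S,2S,5S,7S,8S,9R,10R) | CC(=O)O[C@H]1C[C@@]23COC(=O)C2=C[C@H](O)[C@H]2c4occc4C(=O)C[C@@](C)([C@@H]1C)[C@@H]23 | target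

**Totals**
Total steps: 22. Longest linear sequence: 22 steps (1 → 32; the route is fully linear).

**Steps most likely to fail and their fallbacks**

Step 18 (allylic oxidation of the electron-poor alkylidene lactone). If the catalytic oxidation is sluggish or unselective, the fallback sets out from 24 and comes back at 25. A Wohl–Ziegler radical bromination (NBS, AIBN, PhCF3, 80 °C) gives the 2-bromo lactone F1 as a mixture of C2 epimers. Kornblum–Ganem oxidation (AgBF4, DMSO, rt; then Et3N) then converts the allylic bromide into the ketone 25. This replaces C–H oxidation by halogenation followed by sulfoxide-mediated oxidation.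

Step 20 (furan attachment at the hindered C1). If the ionic addition fails for steric reasons, the fallback sets out from 26, through the same silyl dienol ether 28, and comes back at 29. Treatment of 28 with NBS (THF, −78 °C) and aqueous work-up gives the 1-bromo-2-oxo acid F2. Visible-light photoredox coupling with excess furan (Ru(bpy)3Cl2 1 mol%, 2,6-lutidine, DMF, blue LEDs) adds the α-keto radical to the furan 2-position and rearomatizes to 29. A radical C–C bond formation is less sensitive to the neopentyl environment than the polar addition.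

Step 21 (Friedel–Crafts ring closure). It can fail through furan polymerization, acylation of the C2 enol, or a reluctant seven-membered ring. The fallback reverses the order of the two ring bonds; it sets out from 26 and comes back at 31. The acid is converted (1-chloro-N,N,2-trimethylprop-1-en-1-amine, CH2Cl2) into the acid chloride F3. Stille acylation with tributyl(furan-3-yl)stannane (PdCl2(PPh3)2, toluene, 60 °C) gives the 3-furyl ketone F4, so C12–C13 is made first. Anodic methoxylation of the furan (MeOH, Et4NOTs, graphite anode, −20 °C) gives the 2,5-dimethoxy-2,5-dihydrofuran-3-yl ketone F5. Silylation (TBSOTf, Et3N) gives the silyl dienol ether F6. With TMSOTf at −78 → −20 °C, F6 adds intramolecularly through C1 to the acetal carbon next to the acyl group and loses methanol, giving 31 directly.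

**Further compounds**
F1 | step 18 | 2-bromo-Δ3-18,19-olide tert-butyl ester (C2 epimers) | CC(=O)O[C@H]1C[C@@]23COC(=O)C2=CC(Br)C[C@@H]3[C@](CC(=O)OC(C)(C)C)(C)[C@@H]1C
F2 | step 20 | 1-bromo-2-oxo-Δ3-18,19-olide C12 acid (C1 epimers) | CC(=O)O[C@H]1C[C@@]23COC(=O)C2=CC(=O)C(Br)[C@@H]3[C@](CC(=O)O)(C)[C@@H]1C
F3 | step 21 | acid chloride of 26 | CC(=O)O[C@H]1C[C@@]23COC(=O)C2=CC(=O)C[C@@H]3[C@](CC(=O)Cl)(C)[C@@H]1C
F4 | step 21 | 3-furyl ketone (C12 ketone on furan C13, ring still open) | CC(=O)O[C@H]1C[C@@]23COC(=O)C2=CC(=O)C[C@@H]3[C@](CC(=O)c2ccoc2)(C)[C@@H]1C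
F5 | step 21 | 2,5-dimethoxy-2,5-dihydrofuran-3-yl ketone (acetal epimers) | CC(=O)O[C@H]1C[C@@]23COC(=O)C2=CC(=O)C[C@@H]3[C@](CC(=O)C2=CC(OC)OC2OC)(C)[C@@H]1C
F6 | step 21 | tert-butyldimethylsilyl dienol ether of F5 | CC(=O)O[C@H]1C[C@@]23COC(=O)C2=CC(O[Si](C)(C)C(C)(C)C)=C[C@@H]3[C@](CC(=O)C2=CC(OC)OC2OC)(C)[C@@H]1C
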